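**Retrosynthetic overview**
- Cassyformin ⇐ one acid step that removes two aryl MOM groups, a trityl ether and a diethyl acetal from a fully protected 2,3-trans-dihydrobenzofuran.
- The benzofuran benzene ring and the dihydrofuran ring are made together, last: intramolecular inverse-electron-demand Diels–Alder of a 3-(alkynyloxy)pyridazine, then loss of N2.
- The cycloaddition precursor ⇐ SNAr of a secondary alkoxide on a 3-chloro-4-methoxypyridazine that already carries the masked propenal chain at C6 (site-selective Suzuki on 3,6-dichloro-4-methoxypyridazine).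
- Both stereocentres ⇐ one Cu-catalysed enantioselective borylative coupling of the protected aryl aldehyde with a silyl enyne (anti-2-alkynyl-1,3-diol after oxidation).
- Ring order: the pendant arene is bought (5-hydroxyvanillin); the other two rings form in the key step.

The choice of ligand antipode in step 2 sets the absolute configuration drawn.

**Step 1**
Reactants: 1 3,4-dihydroxy-5-methoxybenzaldehyde (5-hydroxyvanillin)
Product: 2 3-methoxy-4,5-bis(methoxymethoxy)benzaldehyde
Conditions: MOMCl (2.6 equiv), i-Pr2NEt (3 equiv), CH2Cl2, 0 °C → rt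
Reagents that add atoms: chloromethyl methyl ether, COCCl
Why: Base-mediated O-alkylation (MOM protection) of both phenols gives acetals that survive base, Pd and 215 °C and fall off in the last acid step; no stereocentre is involved.

**Step 2**
Reactants: 2 3-methoxy-4,5-bis(methoxymethoxy)benzaldehyde; 3 trimethyl(but-3-en-1-yn-1-yl)silane; 4 bis(pinacolato)diboron
Product: 7 (1R,2S)-2-ethynyl-1-[3-methoxy-4,5-bis(methoxymethoxy)phenyl]propane-1,3-diol, via bis-boryl adduct 5 (not isolated), via silyl-alkyne diol 6 (not isolated)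
Conditions: CuCl (5 mol %), Ph-BPE (6 mol %, the enantiomer that furnishes (1R,2S)-7), NaOt-Bu (20 mol %), THF, 22 °C; then aq. NaOH, 30 % H2O2, 0 °C; then MeOH, rt
Reagents that add atoms: hydrogen peroxide, OO
Why: Cu-catalysed enantioselective borylative enyne–aldehyde coupling (borocupration of the alkene, then allenyl-copper propargylation through a closed six-membered transition state) gives the anti adduct, the chiral bisphosphine sets C1 as R and with it C2 as S, and the alkaline peroxide work-up converts C–B into C–OH and cleaves O–B and C(sp)–Si.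

**Step 3**
Reactants: 7 (1R,2S)-2-ethynyl-1-[3-methoxy-4,5-bis(methoxymethoxy)phenyl]propane-1,3-diol
Product: 8 (1R,2S)-1-[3-methoxy-4,5-bis(methoxymethoxy)phenyl]-2-[(trityloxy)methyl]but-3-yn-1-ol
Conditions: TrCl (1.1 equiv), Et3N, DMAP (cat.), CH2Cl2, rt
Reagents that add atoms: trityl chloride, ClC(c1ccccc1)(c1ccccc1)c1ccccc1
Why: Tritylation is sterically selective for the primary hydroxyl, and a trityl ether (unlike a silyl ether) cannot migrate to the neighbouring alkoxide in step 5; the stereocentres are untouched.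

**Step 4**
Reactants: 9 3,6-dichloro-4-methoxypyridazine; 10 2-[(E)-3,3-diethoxyprop-1-en-1-yl]-4,4,5,5-tetramethyl-1,3,2-dioxaborolane
Product: 11 3-chloro-6-[(E)-3,3-diethoxyprop-1-en-1-yl]-4-methoxypyridazine
Conditions: Pd(dppf)Cl2 (3 mol %), K2CO3, 1,4-dioxane/H2O, 70 °C (1.0 equiv of 10)
Reagents that add atoms: none
Why: Site-selective Suzuki–Miyaura coupling, with oxidative addition expected at the C6–Cl bond because it is neither flanked nor π-enriched by the 4-methoxy group; the E geometry of the boronate is retained and the site is confirmed by an NOE between H5 and the vinyl proton.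

**Step 5**
Reactants: 8 (1R,2S)-1-[3-methoxy-4,5-bis(methoxymethoxy)phenyl]-2-[(trityloxy)methyl]but-3-yn-1-ol; 11 3-chloro-6-[(E)-3,3-diethoxyprop-1-en-1-yl]-4-methoxypyridazine
Product: 13 6-[(E)-3,3-diethoxyprop-1-en-1-yl]-4-methoxy-3-{[(1R,2S)-1-[3-methoxy-4,5-bis(methoxymethoxy)phenyl]-2-[(trityloxy)methyl]but-3-yn-1-yl]oxy}pyridazine, via sodium alkoxide 12 (not isolated)
Conditions: NaH (1.05 equiv), THF, 0 °C; then 11 (1.2 equiv), DMF, rt → 50 °C
Reagents that add atoms: none
Why: SNAr (addition–elimination) of the secondary alkoxide at the only remaining C–Cl of the diazine; the C–O bond of the carbinol stereocentre is not broken, so (1R,2S) is retained.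

**Step 6**
Reactants: 13 6-[(E)-3,3-diethoxyprop-1-en-1-yl]-4-methoxy-3-{[(1R,2S)-1-[3-methoxy-4,5-bis(methoxymethoxy)phenyl]-2-[(trityloxy)methyl]but-3-yn-1-yl]oxy}pyridazine
Product: 15 (2R,3S)-5-[(E)-3,3-diethoxyprop-1-en-1-yl]-7-methoxy-2-[3-methoxy-4,5-bis(methoxymethoxy)phenyl]-3-[(trityloxy)methyl]-2,3-dihydro-1-benzofuran, via diazabicyclooctatriene cycloadduct 14 (not isolated)
Conditions: 1,3,5-triisopropylbenzene (0.02 M), BHT (5 mol %), 215 °C, sealed tube, Ar
Reagents that add atoms: none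
Why: Intramolecular inverse-electron-demand Diels–Alder of the tethered terminal alkyne across C3/C6 of the 3-(alkynyloxy)pyridazine, then retro-Diels–Alder loss of N2, forms the benzene ring and the dihydrofuran ring in one operation and fixes O1, OMe and the side chain at C7a, C7 and C5 by construction, while the two tether stereocentres are not touched and become C2 (R) and C3 (S), trans.

**Step 7**
Reactants: 15 (2R,3S)-5-[(E)-3,3-diethoxyprop-1-en-1-yl]-7-methoxy-2-[3-methoxy-4,5-bis(methoxymethoxy)phenyl]-3-[(trityloxy)methyl]-2,3-dihydro-1-benzofuran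
Product: 16 cassyformin, (E)-3-[(2R,3S)-2-(3,4-dihydroxy-5-methoxyphenyl)-3-(hydroxymethyl)-7-methoxy-2,3-dihydro-1-benzofuran-5-yl]prop-2-enal
Conditions: 3 M aq. HCl/THF (1:3), 45 °C, Ar
Reagents that add atoms: water, O
Why: Acid-catalysed hydrolysis of the two aryl MOM acetals, the trityl ether and the diethyl acetal in one operation frees the catechol, the primary alcohol and the (E)-enal; C2 and C3 are not involved, and the 2,3-trans arrangement is the thermodynamically preferred one.

**Compound list**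
1 | 3,4-dihydroxy-5-methoxybenzaldehyde (5-hydroxyvanillin) | COc1cc(C=O)cc(O)c1O | starting material
2 | 3-methoxy-4,5-bis(methoxymethoxy)benzaldehyde | COc1cc(C=O)cc(OCOC)c1OCOC | intermediate
3 | trimethyl(but-3-en-1-yn-1-yl)silane | C=CC#C[Si](C)(C)C | starting material
4 | bis(pinacolato)diboron | CC1(C)OB(OC1(C)C)B1OC(C)(C)C(C)(C)O1 | starting material
5 | 2-{[(1R,2R)-1-[3-methoxy-4,5-bis(methoxymethoxy)phenyl]-2-[(4,4,5,5-tetramethyl-1,3,2-dioxaborolan-2-yl)methyl]-4-(trimethylsilyl)but-3-yn-1-yl]oxy}-4,4,5,5-tetramethyl-1,3,2-dioxaborolane (same spatial arrangement as 7; the C2 descriptor differs only because CH2B ranks below the alkyne) | COc1cc([C@H](OB2OC(C)(C)C(C)(C)O2)[C@H](CB2OC(C)(C)C(C)(C)O2)C#C[Si](C)(C)C)cc(OCOC)c1OCOC | intermediate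
6 | (1R,2S)-1-[3-methoxy-4,5-bis(methoxymethoxy)phenyl]-2-[(trimethylsilyl)ethynyl]propane-1,3-diol | COc1cc([C@H](O)[C@H](CO)C#C[Si](C)(C)C)cc(OCOC)c1OCOC | intermediate
7 | (1R,2S)-2-ethynyl-1-[3-methoxy-4,5-bis(methoxymethoxy)phenyl]propane-1,3-diol | COc1cc([C@H](O)[C@H](CO)C#C)cc(OCOC)c1OCOC | intermediate
8 | (1R,2S)-1-[3-methoxy-4,5-bis(methoxymethoxy)phenyl]-2-[(trityloxy)methyl]but-3-yn-1-ol | COc1cc([C@H](O)[C@H](COC(c2ccccc2)(c2ccccc2)c2ccccc2)C#C)cc(OCOC)c1OCOC | intermediate
9 | 3,6-dichloro-4-methoxypyridazine | COc1cc(Cl)nnc1Cl | starting material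
10 | 2-[(E)-3,3-diethoxyprop-1-en-1-yl]-4,4,5,5-tetramethyl-1,3,2-dioxaborolane | CCOC(OCC)/C=C/B1OC(C)(C)C(C)(C)O1 | starting material
11 | 3-chloro-6-[(E)-3,3-diethoxyprop-1-en-1-yl]-4-methoxypyridazine | COc1cc(/C=C/C(OCC)OCC)nnc1Cl | intermediate
12 | sodium (1R,2S)-1-[3-methoxy-4,5-bis(methoxymethoxy)phenyl]-2-[(trityloxy)methyl]but-3-yn-1-olate | COc1cc([C@H]([O-])[C@H](COC(c2ccccc2)(c2ccccc2)c2ccccc2)C#C)cc(OCOC)c1OCOC.[Na+] | intermediate
13 | 6-[(E)-3,3-diethoxyprop-1-en-1-yl]-4-methoxy-3-{[(1R,2S)-1-[3-methoxy-4,5-bis(methoxymethoxy)phenyl]-2-[(trityloxy)methyl]but-3-yn-1-yl]oxy}pyridazine | COc1cc([C@H](Oc2nnc(/C=C/C(OCC)OCC)cc2OC)[C@H](COC(c2ccccc2)(c2ccccc2)c2ccccc2)C#C)cc(OCOC)c1OCOC | intermediate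
14 | 2,3-diazabicyclo[2.2.2]octa-2,5,7-triene cycloadduct of 13 (alkyne added across pyridazine C3/C6, dihydrofuran ring fused; bridgehead configuration depends on the face of attack and is left open, both faces give 15) | COc1cc([C@@H]2OC34N=NC(/C=C/C(OCC)OCC)(C=C3OC)C=C4[C@H]2COC(c2ccccc2)(c2ccccc2)c2ccccc2)cc(OCOC)c1OCOC | intermediate
15 | (2R,3S)-5-[(E)-3,3-diethoxyprop-1-en-1-yl]-7-methoxy-2-[3-methoxy-4,5-bis(methoxymethoxy)phenyl]-3-[(trityloxy)methyl]-2,3-dihydro-1-benzofuran | COc1cc([C@@H]2Oc3c(OC)cc(/C=C/C(OCC)OCC)cc3[C@H]2COC(c2ccccc2)(c2ccccc2)c2ccccc2)cc(OCOC)c1OCOC | intermediate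
16 | cassyformin, (E)-3-[(2R,3S)-2-(3,4-dihydroxy-5-methoxyphenyl)-3-(hydroxymethyl)-7-methoxy-2,3-dihydro-1-benzofuran-5-yl]prop-2-enal | COc1cc([C@@H]2Oc3c(OC)cc(/C=C/C=O)cc3[C@H]2CO)cc(O)c1O | target

**Total step count:** 7
**Longest linear sequence:** 6 steps (steps 1, 2, 3, 5, 6, 7); step 4 is a one-step side branch.

**Three steps most likely to fail**

Step 6 (cycloaddition). The diazine carries two donor oxygens, so more than 200 °C is needed; at that temperature retro-ene loss of the pyridazinone from the benzylic heteroaryl ether, or an O→N benzyl shift, may compete. The fallback sets out from alcohol 8 and comes back at 15. It makes the diazine more electron-poor with chlorine and attaches the side chain only after the rings are built. Purchased 6-chloro-4-methoxypyridazin-3-amine is diazotised in HF·pyridine (NaNO2, 0 → 40 °C) via the diazonium fluoride F1 to 6-chloro-3-fluoro-4-methoxypyridazine F2. The alkoxide 12 (from 8 and NaH) displaces fluoride at 0 °C to rt with full site control and gives the chloro ether F3. F3 is heated in triisopropylbenzene (about 180–190 °C) and passes through the cycloadduct F4 to the 5-chloro-2,3-dihydrobenzofuran F5. Suzuki coupling of this aryl chloride with 10 (XPhos Pd G3, K3PO4, dioxane/H2O, 90 °C) gives 15.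

Step 5 (SNAr). The C3–Cl bond is flanked and π-enriched by the 4-methoxy group and the alkoxide is hindered; attack at C4 (methoxy exchange) or base-induced alkyne-to-allene isomerisation may compete. The fallback sets out from 6 (isolated by leaving out the methanol stage of step 2) and comes back at 13. It forms the aryl ether by Pd catalysis with the alkyne masked. 6 is tritylated as in step 3 to the silyl-alkyne alcohol F6. Pd-catalysed C–O cross-coupling of F6 with 11 (RockPhos Pd G3, Cs2CO3, toluene, 90 °C) gives the silyl-alkyne ether F7. K2CO3 in MeOH then removes the silyl group and gives 13.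

Step 4 (site-selective Suzuki). The preference for C6 over C3 is argued from electronics and sterics but is not proven for this 4-methoxy compound, and double coupling is possible. The fallback sets out from 10 and comes back at 11. It uses a building block whose only halogen is at C6. Purchased 6-chloro-4-methoxypyridazin-3-amine is coupled with 10 under the step-4 conditions to the aminopyridazine F8. Non-aqueous diazotisation and chlorination (t-BuONO, CuCl2, MeCN, 60 °C) via the diazonium chloride F9 then gives 11 with unambiguous regiochemistry.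

**Further compounds**
F1 | step 6 | 6-chloro-4-methoxypyridazine-3-diazonium fluoride | COc1cc(Cl)nnc1[N+]#N.[F-]
F2 | step 6 | 6-chloro-3-fluoro-4-methoxypyridazine | COc1cc(Cl)nnc1F
F3 | step 6 | 6-chloro-4-methoxy-3-{[(1R,2S)-1-[3-methoxy-4,5-bis(methoxymethoxy)phenyl]-2-[(trityloxy)methyl]but-3-yn-1-yl]oxy}pyridazine | COc1cc([C@H](Oc2nnc(Cl)cc2OC)[C@H](COC(c2ccccc2)(c2ccccc2)c2ccccc2)C#C)cc(OCOC)c1OCOC
F4 | step 6 | 2,3-diazabicyclo[2.2.2]octa-2,5,7-triene cycloadduct of F3 (bridgehead configuration left open) | COc1cc([C@@H]2OC34N=NC(Cl)(C=C3OC)C=C4[C@H]2COC(c2ccccc2)(c2ccccc2)c2ccccc2)cc(OCOC)c1OCOC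
F5 | step 6 | (2R,3S)-5-chloro-7-methoxy-2-[3-methoxy-4,5-bis(methoxymethoxy)phenyl]-3-[(trityloxy)methyl]-2,3-dihydro-1-benzofuran | COc1cc([C@@H]2Oc3c(OC)cc(Cl)cc3[C@H]2COC(c2ccccc2)(c2ccccc2)c2ccccc2)cc(OCOC)c1OCOC
F6 | step 5 | (1R,2S)-1-[3-methoxy-4,5-bis(methoxymethoxy)phenyl]-4-(trimethylsilyl)-2-[(trityloxy)methyl]but-3-yn-1-ol | COc1cc([C@H](O)[C@H](COC(c2ccccc2)(c2ccccc2)c2ccccc2)C#C[Si](C)(C)C)cc(OCOC)c1OCOC
F7 | step 5 | 6-[(E)-3,3-diethoxyprop-1-en-1-yl]-4-methoxy-3-{[(1R,2S)-1-[3-methoxy-4,5-bis(methoxymethoxy)phenyl]-4-(trimethylsilyl)-2-[(trityloxy)methyl]but-3-yn-1-yl]oxy}pyridazine | COc1cc([C@H](Oc2nnc(/C=C/C(OCC)OCC)cc2OC)[C@H](COC(c2ccccc2)(c2ccccc2)c2ccccc2)C#C[Si](C)(C)C)cc(OCOC)c1OCOC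
F8 | step 4 | 6-[(E)-3,3-diethoxyprop-1-en-1-yl]-4-methoxypyridazin-3-amine | COc1cc(/C=C/C(OCC)OCC)nnc1N
F9 | step 4 | 6-[(E)-3,3-diethoxyprop-1-en-1-yl]-4-methoxypyridazine-3-diazonium chloride | COc1cc(/C=C/C(OCC)OCC)nnc1[N+]#N.[Cl-]
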